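**Retrosynthetic overview**

1. The ten-membered ring (C1–C10) is opened last at C5=C6 (ring-closing metathesis); before that the C7/C8 butenolide is cut by an intramolecular Horner–Wadsworth–Emmons reaction to a C8 ketone, whose C7 carbinol comes from a γ-alkoxyallylboration of a C8 aldehyde.
2. The C2 propanoate and C14 acetate are read as a 1,3-diketone: C14 of the cyclohexene (C1, C10–C14) lies between C13H2 and quaternary C1, and C1 also carries the C2 carbonyl, so the ring is a 2-acyl-2-methylcyclohex-4-enone.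
3. This is the feature that allows the key step: C13 and C1 are the terminal and central carbons of a β-diketone, and C12=C11(Me)–C10 with C9–C8 is a (Z)-γ-methyl-δ-iodo dienal held as its acetal. Cutting C12–C13 and C1–C10 ([3+3]) leaves open-chain diketone 3 and iododiene acetal 8.
4. Forward: C12–C13 by palladium-catalysed coupling at the dianion terminus, then C1–C10 by amine-catalysed 6-exo Michael addition in the same pot; a CBS reduction at C2 and a 1,3-anti Evans–Tishchenko step then set C2 and C14.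
5. Ring order: cyclohexene (step 5), butenolide (step 14), ten-membered ring (step 15).

Key step: step 5

Remark: locants C1–C20 are those of the target's bicyclo[8.4.0]tetradecane core (C1 quaternary, C2 propanoate carbon, C5=C6, C7 lactone CH–O, C8 butenolide β-carbon, C10 ring-fusion CH, C11=C12, C14 acetate carbon); compounds 1, 2, 4 and all reagents are taken as commercial.

**Route**

Step 1
Reactants: 1 3-methylpentane-2,4-dione; 2 3-chloro-2-methylprop-1-ene
Product: 3 3,7-dimethyloct-7-ene-2,4-dione (C3 enolisable, used as the racemate)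
Conditions: NaH, THF, 0 °C; n-BuLi, −10 °C; then 2, −10 °C → rt; aq. NH4Cl
Reagents that add atoms: none
Why: γ-Alkylation of a β-diketone dianion: the second deprotonation takes the less hindered terminal methyl and only that carbanion is alkylated by the allylic chloride; no lasting stereocenter is made.

Step 2
Reactants: 4 prop-2-yn-1-ol
Product: 5 (Z)-3-iodo-2-methylprop-2-en-1-ol
Conditions: MeMgBr (2.5 equiv), CuI (10 mol%), THF, −10 °C → rt; then I2, −10 °C; H2O
Reagents that add atoms: methylmagnesium bromide C[Mg]Br; iodine II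
Why: Copper-catalysed carbomagnesiation of the propargylic alkoxide adds methyl to the internal carbon and leaves magnesium on the terminal carbon cis to the CH2O group (chelate), and iodinolysis with retention gives the Z-iodoalkene.

Step 3
Reactants: 5 (Z)-3-iodo-2-methylprop-2-en-1-ol
Product: 7 (2E,4Z)-5-iodo-4-methylpenta-2,4-dienal, via (Z)-3-iodo-2-methylprop-2-enal 6 (not isolated)
Conditions: MnO2, CH2Cl2, rt; filter; Ph3P=CHCHO (1.05 equiv), toluene, 60 °C
Reagents that add atoms: (triphenylphosphoranylidene)acetaldehyde O=CC=P(c1ccccc1)(c1ccccc1)c1ccccc1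
Why: Allylic oxidation followed by Wittig olefination with the stabilised formyl ylide, which is E-selective and leaves the Z-iodoalkene untouched; the ylide is kept near one equivalent to limit a second homologation.

Step 4
Reactants: 7 (2E,4Z)-5-iodo-4-methylpenta-2,4-dienal
Product: 8 (1Z,3E)-1-iodo-5,5-dimethoxy-2-methylpenta-1,3-diene
Conditions: HC(OMe)3, MeOH, PPTS (cat.), rt
Reagents that add atoms: trimethyl orthoformate COC(OC)OC; methanol CO
Why: Acid-catalysed acetalisation driven by the orthoformate turns the electrophilic dienal into a latent acceptor that is inert to carbanions; no stereocenter is touched.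

Step 5
Reactants: 3 3,7-dimethyloct-7-ene-2,4-dione; 8 (1Z,3E)-1-iodo-5,5-dimethoxy-2-methylpenta-1,3-diene
Product: 10 (2S,3S)-3-(2,2-dimethoxyethyl)-2,4-dimethyl-2-(4-methylpent-4-enoyl)cyclohex-4-en-1-one, via open-chain dienyl diketone acetal 9 (not isolated)
Conditions: 3, NaH, THF, 0 °C; n-BuLi, −20 °C; 8, Pd2(dba)3 (2.5 mol%), XPhos (6 mol%), 0 °C → 40 °C; then AcOH (1.1 equiv), MeOH, (S)-α,α-diphenylprolinol trimethylsilyl ether (20 mol%), PhCO2H (20 mol%), rt
Reagents that add atoms: methanol CO (solvent of the second stage; exchanges with the acetal methoxy groups, no net change)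
Why: Proposed new method: the sodium lithium dianion of 3 is nucleophilic only at its terminal CH2 (the central carbon is a hindered, stabilised diketonate), and zerovalent palladium (oxidative addition into the C–I bond of 8 with retention of the Z geometry, transmetalation, reductive elimination) forms C12–C13 to give 9 with the new CH2 and C10 cis on the C11=C12 alkene; the closest known reactions are γ-alkylation of β-diketone dianions and palladium-catalysed α-alkenylation of ketone enolates with alkenyl halides, and the acetal keeps the diene inert to the carbanion. After neutralisation the amine salt ionises the allylic acetal to a dienyl iminium ion and the enol of the 2-methyl-1,3-diketone adds through C1 to C10 in a 6-exo-trig Michael closure of the cyclohexene ring, methanol then returning the dimethyl acetal; the closest known type is the diarylprolinol silyl ether catalysed Michael addition of 1,3-dicarbonyl compounds to enals. C10 is controlled by the catalyst, whose diphenyl(silyloxy)methyl group shields one face of the E-iminium ion so that C1 bonds on the other (S catalyst, 10S). C1 is controlled by an open transition state in which the small methyl rather than the acyl branch lies next to the catalyst-bearing C9 arm, so that methyl ends cis and the C2 acyl trans to C9. The selectivity needed is 1,4- over 1,6-addition to the dienyl iminium ion, which the tether secures because only attack at C10 gives a six-membered ring and only the Z geometry of C11=C12 lets C1 reach it.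

Step 6
Reactants: 10 (2S,3S)-3-(2,2-dimethoxyethyl)-2,4-dimethyl-2-(4-methylpent-4-enoyl)cyclohex-4-en-1-one
Product: 12 (2S,3S)-3-(2,2-dimethoxyethyl)-2-[(1S)-1-hydroxy-4-methylpent-4-en-1-yl]-2,4-dimethylcyclohex-4-en-1-one, via trimethylsilyl dienol ether 11 (not isolated)
Conditions: LiN(SiMe3)2, THF, −78 °C; Me3SiCl; concentrate, hexane, filter; (R)-2-methyl-CBS-oxazaborolidine (20 mol%), catecholborane, toluene, −78 °C; aq. citric acid, THF, 0 °C
Reagents that add atoms: none
Why: The more acidic allylic α-position (C13) of the ring ketone is enolised and the ketone masked as silyl dienol ether 11, so the CBS reduction is left with the side-chain ketone, where the (R)-catalyst with the quaternary carbon as the large group gives the (S)-carbinol at C2; mild acid returns the ring ketone by α-protonation.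

Step 7
Reactants: 12 (2S,3S)-3-(2,2-dimethoxyethyl)-2-[(1S)-1-hydroxy-4-methylpent-4-en-1-yl]-2,4-dimethylcyclohex-4-en-1-one
Product: 13 (1S)-1-[(1R,2S,6S)-2-(2,2-dimethoxyethyl)-6-hydroxy-1,3-dimethylcyclohex-3-en-1-yl]-4-methylpent-4-en-1-yl propanoate
Conditions: propanal (4 equiv), SmI2 (15 mol%), THF, −10 °C
Reagents that add atoms: propanal CCC=O
Why: Evans–Tishchenko reduction: the samarium-bound hemiacetal formed from propanal on the C2 hydroxyl delivers hydride to the ring ketone through a chair transition state, which gives the 1,3-anti relation (axial 14S hydroxyl, cis to the C2 branch) and places the propanoate on O2 in the same event.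

Step 8
Reactants: 13 (1S)-1-[(1R,2S,6S)-2-(2,2-dimethoxyethyl)-6-hydroxy-1,3-dimethylcyclohex-3-en-1-yl]-4-methylpent-4-en-1-yl propanoate
Product: 14 (1S)-1-[(1S,2S,6S)-6-(acetyloxy)-2-(2,2-dimethoxyethyl)-1,3-dimethylcyclohex-3-en-1-yl]-4-methylpent-4-en-1-yl propanoate
Conditions: Ac2O, DMAP, pyridine, CH2Cl2, rt → 40 °C
Reagents that add atoms: acetic anhydride CC(=O)OC(C)=O
Why: DMAP-catalysed acylation of the hindered axial alcohol; the acetal, the alkenes and the propanoate are inert and no stereocenter is touched.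

Step 9
Reactants: 14 (1S)-1-[(1S,2S,6S)-6-(acetyloxy)-2-(2,2-dimethoxyethyl)-1,3-dimethylcyclohex-3-en-1-yl]-4-methylpent-4-en-1-yl propanoate
Product: 15 (1S)-1-[(1S,2S,6S)-6-(acetyloxy)-1,3-dimethyl-2-(2-oxoethyl)cyclohex-3-en-1-yl]-4-methylpent-4-en-1-yl propanoate
Conditions: PPTS (cat.), acetone/H2O (9:1), 40 °C
Reagents that add atoms: water O
Why: Mild acid hydrolysis of the dimethyl acetal frees the C8 aldehyde without touching the two esters or the 1,1-disubstituted alkene.

Step 10
Reactants: 15 (1S)-1-[(1S,2S,6S)-6-(acetyloxy)-1,3-dimethyl-2-(2-oxoethyl)cyclohex-3-en-1-yl]-4-methylpent-4-en-1-yl propanoate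
Product: 16 (1S)-1-[(1S,2S,6S)-6-(acetyloxy)-2-[(2S,3S)-2-hydroxy-3-(methoxymethoxy)pent-4-en-1-yl]-1,3-dimethylcyclohex-3-en-1-yl]-4-methylpent-4-en-1-yl propanoate
Conditions: allyl methoxymethyl ether, s-BuLi, THF, −78 °C; (+)-Ipc2BOMe [from (−)-α-pinene]; BF3·OEt2; then 15, −78 °C; NaBO3·4H2O, THF/H2O, rt
Reagents that add atoms: 3-(methoxymethoxy)prop-1-ene C=CCOCOC
Why: Asymmetric γ-alkoxyallylboration (Brown type): the (Z)-γ-alkoxyallylborane adds to the aldehyde through a chair six-membered transition state to give the syn 1,2-diol monoether, and the isopinocampheyl groups set C7 as S (C8 also S, erased in step 11), by the same facial sense as the parent B-allyl reagent.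

Step 11
Reactants: 16 (1S)-1-[(1S,2S,6S)-6-(acetyloxy)-2-[(2S,3S)-2-hydroxy-3-(methoxymethoxy)pent-4-en-1-yl]-1,3-dimethylcyclohex-3-en-1-yl]-4-methylpent-4-en-1-yl propanoate
Product: 17 (1S)-1-[(1S,2S,6S)-6-(acetyloxy)-2-[(3S)-3-(methoxymethoxy)-2-oxopent-4-en-1-yl]-1,3-dimethylcyclohex-3-en-1-yl]-4-methylpent-4-en-1-yl propanoate
Conditions: Dess–Martin periodinane, pyridine, CH2Cl2, 0 °C → rt
Reagents that add atoms: none
Why: Dess–Martin oxidation of the secondary alcohol to the C8 ketone under buffered conditions that should not epimerise the adjacent C7 center.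

Step 12
Reactants: 17 (1S)-1-[(1S,2S,6S)-6-(acetyloxy)-2-[(3S)-3-(methoxymethoxy)-2-oxopent-4-en-1-yl]-1,3-dimethylcyclohex-3-en-1-yl]-4-methylpent-4-en-1-yl propanoate
Product: 18 (1S)-1-[(1S,2S,6S)-6-(acetyloxy)-2-[(3S)-3-hydroxy-2-oxopent-4-en-1-yl]-1,3-dimethylcyclohex-3-en-1-yl]-4-methylpent-4-en-1-yl propanoate
Conditions: ZnBr2, n-PrSH, CH2Cl2, 0 °C
Reagents that add atoms: none
Why: Lewis acid and thiol cleave the methoxymethyl ether by transfer of its CH2OMe group to sulfur, leaving the esters and the C7 center untouched.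

Step 13
Reactants: 18 (1S)-1-[(1S,2S,6S)-6-(acetyloxy)-2-[(3S)-3-hydroxy-2-oxopent-4-en-1-yl]-1,3-dimethylcyclohex-3-en-1-yl]-4-methylpent-4-en-1-yl propanoate
Product: 19 (1S)-1-[(1S,2S,6S)-6-(acetyloxy)-2-[(3S)-3-{[2-(diethoxyphosphoryl)propanoyl]oxy}-2-oxopent-4-en-1-yl]-1,3-dimethylcyclohex-3-en-1-yl]-4-methylpent-4-en-1-yl propanoate (both epimers at the phosphonate carbon)
Conditions: 2-(diethoxyphosphoryl)propanoic acid, DCC, DMAP (cat.), CH2Cl2, 0 °C
Reagents that add atoms: 2-(diethoxyphosphoryl)propanoic acid CCOP(=O)(OCC)C(C)C(=O)O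
Why: Steglich esterification places the phosphonate on O7 under near-neutral conditions; the phosphonate α-carbon is lost as a stereocenter in step 14.

Step 14
Reactants: 19 (1S)-1-[(1S,2S,6S)-6-(acetyloxy)-2-[(3S)-3-{[2-(diethoxyphosphoryl)propanoyl]oxy}-2-oxopent-4-en-1-yl]-1,3-dimethylcyclohex-3-en-1-yl]-4-methylpent-4-en-1-yl propanoate
Product: 20 (1S)-1-[(1S,2S,6S)-6-(acetyloxy)-2-{[(2S)-2-ethenyl-4-methyl-5-oxo-2,5-dihydrofuran-3-yl]methyl}-1,3-dimethylcyclohex-3-en-1-yl]-4-methylpent-4-en-1-yl propanoate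
Conditions: LiCl, i-Pr2NEt, MeCN, 0 °C → rt
Reagents that add atoms: none
Why: Intramolecular Horner–Wadsworth–Emmons reaction under LiCl/amine (Masamune–Roush) conditions closes the butenolide by 5-exo addition to the C8 ketone and elimination; the weak base is chosen to spare the allylic C7 hydrogen.

Step 15
Reactants: 20 (1S)-1-[(1S,2S,6S)-6-(acetyloxy)-2-{[(2S)-2-ethenyl-4-methyl-5-oxo-2,5-dihydrofuran-3-yl]methyl}-1,3-dimethylcyclohex-3-en-1-yl]-4-methylpent-4-en-1-yl propanoate
Product: 21 target CNP0112230.2, (1S,2S,5Z,7S,10S,14S)-configured 14-acetate 2-propanoate tricyclic lactone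
Conditions: second-generation Grubbs catalyst (10 mol%), toluene (1 mM), 80 °C, argon sparge
Reagents that add atoms: none
Why: Ring-closing metathesis between the C7 vinyl group and the 1,1-disubstituted alkene closes the ten-membered ring at high dilution; the ring size allows only the Z trisubstituted alkene, and the tetrasubstituted butenolide and trisubstituted ring alkenes should not take part.

**Compound list**

1 | 3-methylpentane-2,4-dione | CC(=O)C(C)C(C)=O | starting material
2 | 3-chloro-2-methylprop-1-ene | CC(=C)CCl | starting material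
3 | 3,7-dimethyloct-7-ene-2,4-dione | CC(=O)C(C)C(=O)CCC(C)=C | intermediate
4 | prop-2-yn-1-ol | C#CCO | starting material
5 | (Z)-3-iodo-2-methylprop-2-en-1-ol | OC/C(C)=C\I | intermediate
6 | (Z)-3-iodo-2-methylprop-2-enal | O=C/C(C)=C\I | intermediate
7 | (2E,4Z)-5-iodo-4-methylpenta-2,4-dienal | O=C/C=C/C(C)=C\I | intermediate
8 | (1Z,3E)-1-iodo-5,5-dimethoxy-2-methylpenta-1,3-diene | COC(OC)/C=C/C(C)=C\I | intermediate
9 | (9Z,11E)-13,13-dimethoxy-2,6,10-trimethyltrideca-1,9,11-triene-5,7-dione | C=C(C)CCC(=O)C(C)C(=O)C/C=C(C)\C=C\C(OC)OC | intermediate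
10 | (2S,3S)-3-(2,2-dimethoxyethyl)-2,4-dimethyl-2-(4-methylpent-4-enoyl)cyclohex-4-en-1-one | C[C@]1(C(=O)CCC(C)=C)C(=O)CC=C(C)[C@@H]1CC(OC)OC | intermediate
11 | 1-[(1R,6S)-6-(2,2-dimethoxyethyl)-1,5-dimethyl-2-[(trimethylsilyl)oxy]cyclohexa-2,4-dien-1-yl]-4-methylpent-4-en-1-one | C[C@]1(C(=O)CCC(C)=C)C(O[Si](C)(C)C)=CC=C(C)[C@@H]1CC(OC)OC | intermediate
12 | (2S,3S)-3-(2,2-dimethoxyethyl)-2-[(1S)-1-hydroxy-4-methylpent-4-en-1-yl]-2,4-dimethylcyclohex-4-en-1-one | C[C@]1([C@@H](O)CCC(C)=C)C(=O)CC=C(C)[C@@H]1CC(OC)OC | intermediate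
13 | (1S)-1-[(1R,2S,6S)-2-(2,2-dimethoxyethyl)-6-hydroxy-1,3-dimethylcyclohex-3-en-1-yl]-4-methylpent-4-en-1-yl propanoate | C[C@]1([C@@H](OC(=O)CC)CCC(C)=C)[C@@H](O)CC=C(C)[C@@H]1CC(OC)OC | intermediate
14 | (1S)-1-[(1S,2S,6S)-6-(acetyloxy)-2-(2,2-dimethoxyethyl)-1,3-dimethylcyclohex-3-en-1-yl]-4-methylpent-4-en-1-yl propanoate | C[C@]1([C@@H](OC(=O)CC)CCC(C)=C)[C@@H](OC(C)=O)CC=C(C)[C@@H]1CC(OC)OC | intermediate
15 | (1S)-1-[(1S,2S,6S)-6-(acetyloxy)-1,3-dimethyl-2-(2-oxoethyl)cyclohex-3-en-1-yl]-4-methylpent-4-en-1-yl propanoate | C[C@]1([C@@H](OC(=O)CC)CCC(C)=C)[C@@H](OC(C)=O)CC=C(C)[C@@H]1CC=O | intermediate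
16 | (1S)-1-[(1S,2S,6S)-6-(acetyloxy)-2-[(2S,3S)-2-hydroxy-3-(methoxymethoxy)pent-4-en-1-yl]-1,3-dimethylcyclohex-3-en-1-yl]-4-methylpent-4-en-1-yl propanoate | C[C@]1([C@@H](OC(=O)CC)CCC(C)=C)[C@@H](OC(C)=O)CC=C(C)[C@@H]1C[C@H](O)[C@@H](OCOC)C=C | intermediate
17 | (1S)-1-[(1S,2S,6S)-6-(acetyloxy)-2-[(3S)-3-(methoxymethoxy)-2-oxopent-4-en-1-yl]-1,3-dimethylcyclohex-3-en-1-yl]-4-methylpent-4-en-1-yl propanoate | C[C@]1([C@@H](OC(=O)CC)CCC(C)=C)[C@@H](OC(C)=O)CC=C(C)[C@@H]1CC(=O)[C@@H](OCOC)C=C | intermediate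
18 | (1S)-1-[(1S,2S,6S)-6-(acetyloxy)-2-[(3S)-3-hydroxy-2-oxopent-4-en-1-yl]-1,3-dimethylcyclohex-3-en-1-yl]-4-methylpent-4-en-1-yl propanoate | C[C@]1([C@@H](OC(=O)CC)CCC(C)=C)[C@@H](OC(C)=O)CC=C(C)[C@@H]1CC(=O)[C@@H](O)C=C | intermediate
19 | (1S)-1-[(1S,2S,6S)-6-(acetyloxy)-2-[(3S)-3-{[2-(diethoxyphosphoryl)propanoyl]oxy}-2-oxopent-4-en-1-yl]-1,3-dimethylcyclohex-3-en-1-yl]-4-methylpent-4-en-1-yl propanoate | C[C@]1([C@@H](OC(=O)CC)CCC(C)=C)[C@@H](OC(C)=O)CC=C(C)[C@@H]1CC(=O)[C@@H](OC(=O)C(C)P(=O)(OCC)OCC)C=C | intermediate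
20 | (1S)-1-[(1S,2S,6S)-6-(acetyloxy)-2-{[(2S)-2-ethenyl-4-methyl-5-oxo-2,5-dihydrofuran-3-yl]methyl}-1,3-dimethylcyclohex-3-en-1-yl]-4-methylpent-4-en-1-yl propanoate | C[C@]1([C@@H](OC(=O)CC)CCC(C)=C)[C@@H](OC(C)=O)CC=C(C)[C@@H]1CC2=C(C)C(=O)O[C@H]2C=C | intermediate
21 | CNP0112230.2, (1S,2S,5Z,7S,10S,14S)-14-acetate 2-propanoate tricyclic lactone | CCC(=O)O[C@H]1CC/C(C)=C\[C@@H]2OC(=O)C(C)=C2C[C@H]2C(C)=CC[C@H](OC(C)=O)[C@]12C | target

**Step count and risks**

Total steps: 15. Longest linear sequence: 14 steps (from 4 through steps 2–15 to 21); step 1 is the only step off this line.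

Step 5 is the step most likely to fail. The palladium coupling may take place at the central diketonate carbon, or base may move the skipped diene of 9 into conjugation before it cyclises. In the second stage, reversible trienamine formation may scramble the C11=C12 geometry or lower the facial control. The fallback uses known reactions and makes the two bonds one at a time, C1–C10 first; it sets out from 3 and 7 and comes back at 10. The same prolinol silyl ether catalyst (PhCO2H, CH2Cl2, rt) should add 3 through its central carbon to the β-carbon of dienal 7 in an intermolecular iminium-catalysed Michael addition, giving (3R,4R)-4-acetyl-3-[(1Z)-1-iodoprop-1-en-2-yl]-4,8-dimethyl-5-oxonon-8-enal F1. HC(OMe)3, MeOH and PPTS should then give (3R,4R)-4-acetyl-3-[(1Z)-1-iodoprop-1-en-2-yl]-1,1-dimethoxy-4,8-dimethylnon-8-en-5-one F2. An intramolecular palladium-catalysed ketone α-alkenylation (Pd2(dba)3, XPhos, LiN(SiMe3)2, toluene, 60 °C) would join the acetyl methyl carbon to the alkenyl iodide carbon and give 10.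

Step 15 is the second. Oligomerisation may compete with closure of the strained ten-membered ring, or the catalyst may not turn over at the 1,1-disubstituted alkene. The fallback moves ring closure to an earlier and more flexible substrate; it sets out from 16 and comes back at 21. Ring-closing metathesis of 16 (second-generation Grubbs catalyst, toluene, 80 °C, high dilution), where C8 is still sp3 and no butenolide is fused, should give (1S,2S,5Z,7S,8S,10S,14S)-14-(acetyloxy)-8-hydroxy-7-(methoxymethoxy)-1,5,11-trimethylbicyclo[8.4.0]tetradeca-5,11-dien-2-yl propanoate F3. Dess–Martin oxidation should give (1S,2S,5Z,7S,10S,14S)-14-(acetyloxy)-7-(methoxymethoxy)-1,5,11-trimethyl-8-oxobicyclo[8.4.0]tetradeca-5,11-dien-2-yl propanoate F4. ZnBr2 and n-PrSH should give (1S,2S,5Z,7S,10S,14S)-14-(acetyloxy)-7-hydroxy-1,5,11-trimethyl-8-oxobicyclo[8.4.0]tetradeca-5,11-dien-2-yl propanoate F5. Esterification with 2-(diethoxyphosphoryl)propanoic acid (DCC, DMAP) should give (1S,2S,5Z,7S,10S,14S)-14-(acetyloxy)-7-{[2-(diethoxyphosphoryl)propanoyl]oxy}-1,5,11-trimethyl-8-oxobicyclo[8.4.0]tetradeca-5,11-dien-2-yl propanoate F6. The intramolecular Horner–Wadsworth–Emmons reaction (LiCl, i-Pr2NEt, MeCN) would then annulate the butenolide onto the preformed ring and give 21.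

Step 6 is the third. Enol silane formation may occur at the wrong ketone, the borane reduction of the neopentyl ketone may be slow or poorly selective, or the alkene may move into conjugation when the dienol ether is hydrolysed. The fallback reverses the order in which the two carbinol centers are made; it sets out from 10 and comes back at 14. LiBH(s-Bu)3 (THF, −78 °C) should reduce the more reactive ring ketone from the equatorial direction, as with other 2,2-disubstituted cyclohexanones, to the axial alcohol 1-[(1R,2S,6S)-2-(2,2-dimethoxyethyl)-6-hydroxy-1,3-dimethylcyclohex-3-en-1-yl]-4-methylpent-4-en-1-one F7. An Evans–Tishchenko reaction with acetaldehyde (SmI2 cat., THF, −10 °C) should then reduce the side-chain ketone 1,3-anti and leave the acetate on O14, giving (1S,5S,6S)-5-(2,2-dimethoxyethyl)-6-[(1S)-1-hydroxy-4-methylpent-4-en-1-yl]-4,6-dimethylcyclohex-3-en-1-yl acetate F8. Propanoic anhydride, DMAP and pyridine would give 14.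

**Further compounds**

F1 | step 5 | (3R,4R)-4-acetyl-3-[(1Z)-1-iodoprop-1-en-2-yl]-4,8-dimethyl-5-oxonon-8-enal | C[C@@](C(C)=O)(C(=O)CCC(C)=C)[C@@H](CC=O)/C(C)=C\I
F2 | step 5 | (3R,4R)-4-acetyl-3-[(1Z)-1-iodoprop-1-en-2-yl]-1,1-dimethoxy-4,8-dimethylnon-8-en-5-one | C[C@@](C(C)=O)(C(=O)CCC(C)=C)[C@@H](CC(OC)OC)/C(C)=C\I
F3 | step 15 | (1S,2S,5Z,7S,8S,10S,14S)-14-(acetyloxy)-8-hydroxy-7-(methoxymethoxy)-1,5,11-trimethylbicyclo[8.4.0]tetradeca-5,11-dien-2-yl propanoate | CCC(=O)O[C@H]1CC/C(C)=C\[C@H](OCOC)[C@@H](O)C[C@H]2C(C)=CC[C@H](OC(C)=O)[C@]12C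
F4 | step 15 | (1S,2S,5Z,7S,10S,14S)-14-(acetyloxy)-7-(methoxymethoxy)-1,5,11-trimethyl-8-oxobicyclo[8.4.0]tetradeca-5,11-dien-2-yl propanoate | CCC(=O)O[C@H]1CC/C(C)=C\[C@H](OCOC)C(=O)C[C@H]2C(C)=CC[C@H](OC(C)=O)[C@]12C
F5 | step 15 | (1S,2S,5Z,7S,10S,14S)-14-(acetyloxy)-7-hydroxy-1,5,11-trimethyl-8-oxobicyclo[8.4.0]tetradeca-5,11-dien-2-yl propanoate | CCC(=O)O[C@H]1CC/C(C)=C\[C@H](O)C(=O)C[C@H]2C(C)=CC[C@H](OC(C)=O)[C@]12C
F6 | step 15 | (1S,2S,5Z,7S,10S,14S)-14-(acetyloxy)-7-{[2-(diethoxyphosphoryl)propanoyl]oxy}-1,5,11-trimethyl-8-oxobicyclo[8.4.0]tetradeca-5,11-dien-2-yl propanoate | CCC(=O)O[C@H]1CC/C(C)=C\[C@H](OC(=O)C(C)P(=O)(OCC)OCC)C(=O)C[C@H]2C(C)=CC[C@H](OC(C)=O)[C@]12C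
F7 | step 6 | 1-[(1R,2S,6S)-2-(2,2-dimethoxyethyl)-6-hydroxy-1,3-dimethylcyclohex-3-en-1-yl]-4-methylpent-4-en-1-one | C[C@]1(C(=O)CCC(C)=C)[C@@H](O)CC=C(C)[C@@H]1CC(OC)OC
F8 | step 6 | (1S,5S,6S)-5-(2,2-dimethoxyethyl)-6-[(1S)-1-hydroxy-4-methylpent-4-en-1-yl]-4,6-dimethylcyclohex-3-en-1-yl acetate | C[C@]1([C@@H](O)CCC(C)=C)[C@@H](OC(C)=O)CC=C(C)[C@@H]1CC(OC)OC
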